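3 questions stand on these flasks, and I reckon them with 1 count: the turnover number N, the product formed per catalyst charged, which is the yield times the substrate charge over the catalyst charge.

in all of them: gas phase 3.8 mM (held); free catalyst 20 µM

| run | substrate | remark | time |
|---|---|---|---|
| Thursday's | 4.4 mM | run made earlier |  |
| Friday's | 16 mM | run made earlier |  |
| birch | 10 mM |  | 2.0 min |
| alder | 3.0 mM |  | 0.50 min |

| run | time / s | product / % | substrate / % |
|---|---|---|---|
| Thursday's | 15.0 | 4.9 | 94.8 |
| Thursday's | 40.0 | 22.4 | 76.5 |
| Thursday's | 80.0 | 49.9 | 50.4 |
| Thursday's | 120 | 69.1 | 32.0 |
| Friday's | 30.0 | 9.5 | 90.0 |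
| Friday's | 60.0 | 22.8 | 78.1 |
| Friday's | 90.0 | 33.0 | 67.4 |
| Friday's | 120 | 41.0 | 58.8 |

(standard deviation of a reading: 0.5 percentage points)

1. the flask that ends with the higher amount of product, in percent of the substrate charged, or "neither" when 2 percentage points or less lies between them (birch / alder / neither)
2. final product, as a percentage of the substrate charged, in birch
3. final product, as a percentage of the substrate charged, in alder

- at the start none of the gas phase is in solution

At 120 s, Thursday's run has made 152 turnovers and Friday's run 328. I solve two extreme versions of birch at 2.0 min. With catalyst and gas held as in Thursday's run, a rate pseudo-first-order in substrate would make the yield at a given time independent of the charge, and birch would stand at Thursday's 69.1%. With the same held, a rate per catalyst independent of substrate would make N at a given time independent of the charge, and Thursday's count would give birch 30.4%. Friday's run falls between these two behaviours: its charge is 3.64 times Thursday's, and its N is 2.16 times Thursday's, a smaller factor than the charge's but above 1.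

These two runs give 0.596 for n, the turnover exponent: the slope of ln N against the logarithm of the charge, at equal time, catalyst and gas. It is a reading. For birch I reckon 248 turnovers, or 49.6%. For alder, interpolating Thursday's readings to 0.50 min gives 15.4%, or 33.9 turnovers. Holding n at this earlier time gives 27.0 turnovers, or 18.0%, between the extremes of 15.4% and 22.6%. So I put birch ahead of alder.

The forecast also says birch, with 52% and 17%, and holds that “the catalyst is partly saturated by substrate”.

Birch gives 53.1% and alder 16.1%. Spent catalyst stands at 41.4% of the catalyst charged in birch at 2.00 min, against 5.02% in alder at 0.500 min. In turnovers, birch made 265, where n gave 248.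

    gas phase ⇌ dissolved gas, rate k1*(csat - [dissolved gas]) (kL = 0.0320 /s)
    substrate + dissolved gas + free catalyst → free catalyst + product (k = 2.50 × 10⁵ /M²/s)
    substrate + free catalyst → spent catalyst (k = 0.610 /M/s)

Now alder read at 80 s: Thursday's reading at that time is 49.9%, and n, held at this earlier time, carries it to 87.4 turnovers, or 58.3%. The computed flask gives 53.2%.

The readings are calculated on assumed constants; noise was put on by code.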